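**Retrosynthetic overview** (germacrane numbering: ring C1–C10; lactone O–C12(=O)–C11(=C13)–C7–C6; C14 on C10, C15 on C4)
1. Late stage: C8 angelate, C8–OH-directed cis-1,10-epoxide, C13 methylene by Mannich methylenation, C3 (2R)-2-methylbutanoate.
2. Ten-membered ring: ring-closing metathesis at C1=C10 of a C3-allyl/C8-methallyl diene; C3 and C8 carbinols from two catalyst-controlled allylborations; (Z)-C4=C5 from a Still–Gennari olefination of a C5 aldehyde.
3. Lactone: the ring O–C12–C11–C7–C6 is the Baeyer–Villiger image of a cyclobutanone C12–C11–C7–C6, with oxygen inserted between C12 and C6.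
4. Cyclobutanone: [2+2] of a keteniminium C6=C12=N+ (C6 carries C5 as a protected CH2O; nitrogen is a C2-symmetric pyrrolidine) with buta-1,3-diene (C11=C7; its second vinyl is the C8 handle), forming C11–C12 and C6–C7. The enabling feature is the four contiguous lactone carbons C6–C7–C11–C12, with C12 a carbonyl carbon, C6 epimerisable next to it (hence trans to C7), and C7 bearing a carbon (C8) that can be an olefin.
5. Ring order: cyclobutanone, γ-lactone, ten-membered carbocycle, oxirane.

Key step: step 2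

Assumption: the acid starting material and (2R)-2-methylbutanoic acid are purchased, and the facial senses of (R)-/(S)-TRIP are taken from the accepted transition-state models; if one proves opposite, its antipode is used and nothing else changes. The enantiomer of the pyrrolidine auxiliary is chosen so that (2S,3R)-8 is formed.

**Step 1**
Reactants: 1 3-[(4-methoxybenzyl)oxy]propanoic acid; 2 trans-2,5-dimethylpyrrolidine (the enantiomer that delivers 8 in step 2)
Product: 4 1-(trans-2,5-dimethylpyrrolidin-1-yl)-3-[(4-methoxybenzyl)oxy]propan-1-one, via acid chloride 3 (not isolated)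
Conditions: (COCl)2, DMF (cat.), CH2Cl2, 0 °C → rt; then 2, Et3N, CH2Cl2, 0 °C → rt
Reagents that add atoms: none
Why: Acid chloride formation followed by amidation is routine and the hindered C2-symmetric amine is acylated cleanly by the acid chloride; no stereocenter is made.

**Step 2**
Reactants: 4 the amide; 5 buta-1,3-diene
Product: 8 (2S,3R)-2-{[(4-methoxybenzyl)oxy]methyl}-3-vinylcyclobutan-1-one (trans), via keteniminium triflate 6 (not isolated), via cyclobutaniminium triflate 7 (not isolated)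
Conditions: Tf2O, 2,4,6-collidine (2.2 equiv), 5 (10 equiv), ClCH2CH2Cl, −20 → 40 °C (sealed tube); then H2O, rt; then Et3N (cat.), CH2Cl2, rt
Reagents that add atoms: water, O
Why: O-Triflation of 4 and loss of triflic acid give keteniminium 6; a terminal diene carbon (C11) attacks its electrophilic C12, and the resulting allyl cation/enamine pair collapses by C6–C7 bond formation to the four-membered ring (stepwise polar [2+2], ring closed by intramolecular cation–enamine combination), after which water hydrolyses iminium 7 to 8. The closest known reaction type is the keteniminium–olefin [2+2] cycloaddition (Ghosez), including its asymmetric form with C2-symmetric pyrrolidine amides and its use with 1,3-dienes. Regiochemistry (C12 to the diene terminus, C6 to the internal carbon C7) follows from formation of the allyl cation, and keteniminium salts prefer [2+2] over [4+2] with acyclic dienes. C7 is set by the auxiliary, whose trans methyl groups make the two orientations of the diene approaching C12 diastereomeric. C6 is set trans to the vinyl group by equilibration next to the iminium/ketone carbon (thermodynamic control). The step needs enantiofacial control and must avoid diene polymerisation; excess diene, low temperature and a non-nucleophilic base serve the second, the auxiliary the first.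

**Step 3**
Reactants: 8 the cyclobutanone
Product: 9 (4R,5S)-5-{[(4-methoxybenzyl)oxy]methyl}-4-vinyloxolan-2-one (trans)
Conditions: 30% aq. H2O2, AcOH, 0 °C → rt
Reagents that add atoms: hydrogen peroxide, OO
Why: Baeyer–Villiger oxidation of a cyclobutanone is strain-driven and the more substituted α-carbon C6 migrates with retention, so oxygen is inserted between C12 and C6 and the trans C6/C7 relationship is carried into the lactone, while the isolated vinyl group is inert to H2O2/AcOH.

**Step 4**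
Reactants: 9 the vinyl lactone
Product: 10 (2S,3S)-2-{[(4-methoxybenzyl)oxy]methyl}-5-oxooxolane-3-carbaldehyde
Conditions: O3, CH2Cl2, −78 °C (Sudan red end point); then PPh3, −78 °C → rt
Reagents that add atoms: ozone, [O-][O+]=O
Why: Ozonolysis with reductive work-up cleaves the only olefin to the C8 aldehyde under neutral conditions that spare the lactone, and C7 already holds the more stable trans configuration.

**Step 5**
Reactants: 10 the aldehyde
Product: 11 (4R,5S)-4-[(1R)-1-hydroxy-3-methylbut-3-en-1-yl]-5-{[(4-methoxybenzyl)oxy]methyl}oxolan-2-one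
Conditions: 2-methylallylboronic acid pinacol ester, (R)-TRIP [(R)-3,3'-bis(2,4,6-triisopropylphenyl)-1,1'-binaphthyl-2,2'-diyl hydrogen phosphate] (5 mol %), 4 Å molecular sieves, toluene, −30 °C; aq. work-up
Reagents that add atoms: 2-methylallylboronic acid pinacol ester, CC(=C)CB1OC(C)(C)C(C)(C)O1
Why: Chiral phosphoric acid-catalysed allylboration through a closed chair transition state adds the methallyl group to the Re face under catalyst control and sets C8 (R), and the cold neutral conditions avoid β-elimination of the lactone oxygen.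

**Step 6**
Reactants: 11 the homoallylic alcohol
Product: 12 (4S,5S)-4-[(1R)-1-{[tert-butyl(dimethyl)silyl]oxy}-3-methylbut-3-en-1-yl]-5-{[(4-methoxybenzyl)oxy]methyl}oxolan-2-one
Conditions: TBSOTf, 2,6-lutidine, CH2Cl2, −78 °C
Reagents that add atoms: tert-butyldimethylsilyl triflate, CC(C)(C)[Si](C)(C)OS(=O)(=O)C(F)(F)F
Why: Silylation with the silyl triflate and a hindered base is fast at −78 °C, which protects the C8 hydroxyl before it can translactonise onto C12.

**Step 7**
Reactants: 12 the silyl ether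
Product: 13 (4S,5S)-4-[(1R)-1-{[tert-butyl(dimethyl)silyl]oxy}-3-methylbut-3-en-1-yl]-5-(hydroxymethyl)oxolan-2-one
Conditions: DDQ, CH2Cl2/pH 7 buffer, 0 °C → rt
Reagents that add atoms: none
Why: Oxidative cleavage of the p-methoxybenzyl ether by DDQ is selective for the electron-rich arene and leaves the silyl ether, lactone and 1,1-disubstituted olefin intact.

**Step 8**
Reactants: 13 the primary alcohol
Product: 14 (2S,3S)-3-[(1R)-1-{[tert-butyl(dimethyl)silyl]oxy}-3-methylbut-3-en-1-yl]-5-oxooxolane-2-carbaldehyde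
Conditions: Dess–Martin periodinane, CH2Cl2, 0 °C → rt
Reagents that add atoms: none
Why: Dess–Martin oxidation gives the C5 aldehyde under near-neutral conditions, so the α-oxygenated center C6 is not epimerised; the aldehyde is used crude.

**Step 9**
Reactants: 14 the aldehyde
Product: 15 methyl (2Z)-3-[(2R,3S)-3-[(1R)-1-{[tert-butyl(dimethyl)silyl]oxy}-3-methylbut-3-en-1-yl]-5-oxooxolan-2-yl]-2-methylprop-2-enoate
Conditions: methyl 2-[bis(2,2,2-trifluoroethoxy)phosphoryl]propanoate, KN(SiMe3)2, 18-crown-6, THF, −78 °C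
Reagents that add atoms: methyl 2-[bis(2,2,2-trifluoroethoxy)phosphoryl]propanoate, COC(=O)C(C)P(=O)(OCC(F)(F)F)OCC(F)(F)F
Why: In the Still–Gennari variant of the Horner–Wadsworth–Emmons reaction the trifluoroethyl phosphonate eliminates fast from the kinetic adduct and gives the (Z)-trisubstituted enoate (C6 cis to C3), at a temperature where C6 does not epimerise.

**Step 10**
Reactants: 15 the (Z)-enoate
Product: 16 (4S,5R)-4-[(1R)-1-{[tert-butyl(dimethyl)silyl]oxy}-3-methylbut-3-en-1-yl]-5-[(1Z)-3-hydroxy-2-methylprop-1-en-1-yl]oxolan-2-ol (anomers)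
Conditions: i-Bu2AlH (5 equiv), CH2Cl2, −78 → −40 °C; aq. KNaC4H4O6
Reagents that add atoms: none
Why: i-Bu2AlH reduces the enoate to the allylic alcohol and the lactone to the lactol without touching the olefin geometry, and both carbonyl levels are restored in the next step.

**Step 11**
Reactants: 16 the lactol
Product: 17 (2Z)-3-[(2R,3S)-3-[(1R)-1-{[tert-butyl(dimethyl)silyl]oxy}-3-methylbut-3-en-1-yl]-5-oxooxolan-2-yl]-2-methylprop-2-enal
Conditions: TEMPO (cat.), PhI(OAc)2, CH2Cl2, rt
Reagents that add atoms: none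
Why: TEMPO/PhI(OAc)2 oxidises the primary allylic alcohol to the (Z)-enal and the lactol back to the lactone under mild conditions that should not isomerise the olefin.

**Step 12**
Reactants: 17 the (Z)-enal
Product: 18 (4S,5R)-4-[(1R)-1-{[tert-butyl(dimethyl)silyl]oxy}-3-methylbut-3-en-1-yl]-5-[(1Z,3S)-3-hydroxy-2-methylhexa-1,5-dien-1-yl]oxolan-2-one
Conditions: allylboronic acid pinacol ester, (S)-TRIP (5 mol %), 4 Å molecular sieves, toluene, −30 °C; aq. work-up
Reagents that add atoms: allylboronic acid pinacol ester, C=CCB1OC(C)(C)C(C)(C)O1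
Why: The same phosphoric acid-catalysed allylboration with the antipodal catalyst adds allyl to the Si face and sets C3 (S) under catalyst control, at a temperature where the (Z)-enal keeps its geometry.

**Step 13**
Reactants: 18 the allylic alcohol; 19 (2R)-2-methylbutanoic acid
Product: 20 (1Z,3S)-1-[(2R,3S)-3-[(1R)-1-{[tert-butyl(dimethyl)silyl]oxy}-3-methylbut-3-en-1-yl]-5-oxooxolan-2-yl]-2-methylhexa-1,5-dien-3-yl (2R)-2-methylbutanoate
Conditions: 19, EDC·HCl, DMAP (cat.), CH2Cl2, 0 °C → rt
Reagents that add atoms: none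
Why: Steglich esterification acylates the secondary allylic alcohol with retention at C3 and, at 0 °C, without loss of the acid's α-stereocenter.

**Step 14**
Reactants: 20 the diene
Product: 21 (1(10)Z,4Z)-8β-{[tert-butyl(dimethyl)silyl]oxy}-3β-[(2R)-2-methylbutanoyloxy]-13-norgermacra-1(10),4-dien-12,6α-olide (3S,6R,7S,8R; trans-fused lactone, C11 is CH2)
Conditions: second-generation Grubbs catalyst (10 mol %), toluene (1 mM), 80 °C
Reagents that add atoms: none
Why: Ring-closing metathesis between the monosubstituted and the 1,1-disubstituted olefin closes the ten-membered ring with loss of ethene; the (Z)-C4=C5 olefin pre-folds the chain and ring strain should enforce the (Z)-geometry at C1=C10.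

**Step 15**
Reactants: 21 the macrocyclic lactone
Product: 24 (1(10)Z,4Z)-8β-{[tert-butyl(dimethyl)silyl]oxy}-3β-[(2R)-2-methylbutanoyloxy]germacra-1(10),4,11(13)-trien-12,6α-olide (3S,6R,7S,8R), via Mannich base 22 (not isolated), via trimethylammonium iodide 23 (not isolated)
Conditions: LiN(iPr)2 (1.05 equiv), THF, −78 °C; Me2N=CH2+ I−, −78 → 0 °C; MeI, THF/MeOH, rt; aq. NaHCO3, CH2Cl2, rt
Reagents that add atoms: Eschenmoser's salt, C=[N+](C)C.[I-]
Why: The lactone α-CH2 (C11) is the most acidic and least hindered site, so LiN(iPr)2 should enolise it in preference to the α-branched ester, and Mannich reaction, N-methylation and elimination of trimethylamine then give the exo-methylene.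

**Step 16**
Reactants: 24 the silyl ether
Product: 25 (1(10)Z,4Z)-8β-hydroxy-3β-[(2R)-2-methylbutanoyloxy]germacra-1(10),4,11(13)-trien-12,6α-olide (3S,6R,7R,8R)
Conditions: HF·pyridine, pyridine, THF, 0 °C → rt
Reagents that add atoms: none
Why: Buffered HF·pyridine cleaves the secondary silyl ether without touching the esters or the α-methylene lactone.

**Step 17**
Reactants: 25 the homoallylic alcohol
Product: 26 (4Z)-1β,10β-epoxy-8β-hydroxy-3β-[(2R)-2-methylbutanoyloxy]germacra-4,11(13)-dien-12,6α-olide (1R,3S,6R,7R,8R,10S; cis-epoxide)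
Conditions: VO(acac)2 (5 mol %), t-BuOOH, CH2Cl2, 0 °C → rt
Reagents that add atoms: tert-butyl hydroperoxide, CC(C)(C)OO
Why: In this hydroxyl-directed epoxidation the vanadate ester of the homoallylic C8–OH delivers oxygen to the same (β) face of the electron-rich C1=C10 olefin, stereospecifically giving the cis-epoxide, while the acyloxy-flanked C4=C5 and electron-poor C11=C13 olefins should not react.

**Step 18**
Reactants: 26 the epoxy alcohol; 27 angelic acid
Product: 29 the target, (4Z)-8β-angeloyloxy-1β,10β-epoxy-3β-[(2R)-2-methylbutanoyloxy]germacra-4,11(13)-dien-12,6α-olide (1R,3S,6R,7R,8R,10S), via mixed anhydride 28 (not isolated)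
Conditions: 27, 2,4,6-trichlorobenzoyl chloride, Et3N, toluene, rt; then 26, toluene, 70 °C
Reagents that add atoms: none
Why: Acylation with the preformed Yamaguchi-type mixed anhydride, without a nucleophilic catalyst, transfers the (Z)-2-methylbut-2-enoyl group to C8–OH with the least risk of isomerisation to the tiglate.

**Compound list**
1 | 3-[(4-methoxybenzyl)oxy]propanoic acid | COc1ccc(COCCC(=O)O)cc1 | starting material
2 | trans-2,5-dimethylpyrrolidine (one enantiomer; auxiliary stereochemistry not shown here or in 4, 6 and 7) | CC1CCC(C)N1 | starting material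
3 | 3-[(4-methoxybenzyl)oxy]propanoyl chloride | COc1ccc(COCCC(=O)Cl)cc1 | intermediate
4 | 1-(trans-2,5-dimethylpyrrolidin-1-yl)-3-[(4-methoxybenzyl)oxy]propan-1-one | COc1ccc(COCCC(=O)N2C(C)CCC2C)cc1 | intermediate
5 | buta-1,3-diene | C=CC=C | starting material
6 | 1-{3-[(4-methoxybenzyl)oxy]prop-1-en-1-ylidene}-trans-2,5-dimethylpyrrolidin-1-ium trifluoromethanesulfonate | COc1ccc(COCC=C=[N+]2C(C)CCC2C)cc1.[O-]S(=O)(=O)C(F)(F)F | intermediate
7 | 1-[trans-2-{[(4-methoxybenzyl)oxy]methyl}-3-vinylcyclobutylidene]-trans-2,5-dimethylpyrrolidin-1-ium trifluoromethanesulfonate, ring carbons configured as in 8 | COc1ccc(COC[C@@H]2[C@@H](C=C)CC2=[N+]3C(C)CCC3C)cc1.[O-]S(=O)(=O)C(F)(F)F | intermediate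
8 | (2S,3R)-2-{[(4-methoxybenzyl)oxy]methyl}-3-vinylcyclobutan-1-one | O=C1C[C@H](C=C)[C@H]1COCc1ccc(OC)cc1 | intermediate
9 | (4R,5S)-5-{[(4-methoxybenzyl)oxy]methyl}-4-vinyloxolan-2-one | O=C1C[C@H](C=C)[C@@H](COCc2ccc(OC)cc2)O1 | intermediate
10 | (2S,3S)-2-{[(4-methoxybenzyl)oxy]methyl}-5-oxooxolane-3-carbaldehyde | O=C1C[C@H](C=O)[C@@H](COCc2ccc(OC)cc2)O1 | intermediate
11 | (4R,5S)-4-[(1R)-1-hydroxy-3-methylbut-3-en-1-yl]-5-{[(4-methoxybenzyl)oxy]methyl}oxolan-2-one | O=C1C[C@H]([C@H](O)CC(C)=C)[C@@H](COCc2ccc(OC)cc2)O1 | intermediate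
12 | (4S,5S)-4-[(1R)-1-{[tert-butyl(dimethyl)silyl]oxy}-3-methylbut-3-en-1-yl]-5-{[(4-methoxybenzyl)oxy]methyl}oxolan-2-one | O=C1C[C@H]([C@H](O[Si](C)(C)C(C)(C)C)CC(C)=C)[C@@H](COCc2ccc(OC)cc2)O1 | intermediate
13 | (4S,5S)-4-[(1R)-1-{[tert-butyl(dimethyl)silyl]oxy}-3-methylbut-3-en-1-yl]-5-(hydroxymethyl)oxolan-2-one | O=C1C[C@H]([C@H](O[Si](C)(C)C(C)(C)C)CC(C)=C)[C@@H](CO)O1 | intermediate
14 | (2S,3S)-3-[(1R)-1-{[tert-butyl(dimethyl)silyl]oxy}-3-methylbut-3-en-1-yl]-5-oxooxolane-2-carbaldehyde | O=C1C[C@H]([C@H](O[Si](C)(C)C(C)(C)C)CC(C)=C)[C@@H](C=O)O1 | intermediate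
15 | methyl (2Z)-3-[(2R,3S)-3-[(1R)-1-{[tert-butyl(dimethyl)silyl]oxy}-3-methylbut-3-en-1-yl]-5-oxooxolan-2-yl]-2-methylprop-2-enoate | O=C1C[C@H]([C@H](O[Si](C)(C)C(C)(C)C)CC(C)=C)[C@@H](/C=C(/C)C(=O)OC)O1 | intermediate
16 | (4S,5R)-4-[(1R)-1-{[tert-butyl(dimethyl)silyl]oxy}-3-methylbut-3-en-1-yl]-5-[(1Z)-3-hydroxy-2-methylprop-1-en-1-yl]oxolan-2-ol (anomers) | OC1C[C@H]([C@H](O[Si](C)(C)C(C)(C)C)CC(C)=C)[C@@H](/C=C(/C)CO)O1 | intermediate
17 | (2Z)-3-[(2R,3S)-3-[(1R)-1-{[tert-butyl(dimethyl)silyl]oxy}-3-methylbut-3-en-1-yl]-5-oxooxolan-2-yl]-2-methylprop-2-enal | O=C1C[C@H]([C@H](O[Si](C)(C)C(C)(C)C)CC(C)=C)[C@@H](/C=C(/C)C=O)O1 | intermediate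
18 | (4S,5R)-4-[(1R)-1-{[tert-butyl(dimethyl)silyl]oxy}-3-methylbut-3-en-1-yl]-5-[(1Z,3S)-3-hydroxy-2-methylhexa-1,5-dien-1-yl]oxolan-2-one | O=C1C[C@H]([C@H](O[Si](C)(C)C(C)(C)C)CC(C)=C)[C@@H](/C=C(/C)[C@@H](O)CC=C)O1 | intermediate
19 | (2R)-2-methylbutanoic acid | CC[C@@H](C)C(=O)O | starting material
20 | (1Z,3S)-1-[(2R,3S)-3-[(1R)-1-{[tert-butyl(dimethyl)silyl]oxy}-3-methylbut-3-en-1-yl]-5-oxooxolan-2-yl]-2-methylhexa-1,5-dien-3-yl (2R)-2-methylbutanoate | O=C1C[C@H]([C@H](O[Si](C)(C)C(C)(C)C)CC(C)=C)[C@@H](/C=C(/C)[C@@H](OC(=O)[C@H](C)CC)CC=C)O1 | intermediate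
21 | (1(10)Z,4Z)-8β-{[tert-butyl(dimethyl)silyl]oxy}-3β-[(2R)-2-methylbutanoyloxy]-13-norgermacra-1(10),4-dien-12,6α-olide (3S,6R,7S,8R) | C1C(=O)O[C@@H]2/C=C(/C)[C@@H](OC(=O)[C@H](C)CC)C/C=C(/C)C[C@@H](O[Si](C)(C)C(C)(C)C)[C@@H]12 | intermediate
22 | Mannich base of 21, CH2NMe2 on C11 (both C11 epimers) | CN(C)CC1C(=O)O[C@@H]2/C=C(/C)[C@@H](OC(=O)[C@H](C)CC)C/C=C(/C)C[C@@H](O[Si](C)(C)C(C)(C)C)[C@@H]12 | intermediate
23 | trimethylammonium iodide of 22 | C[N+](C)(C)CC1C(=O)O[C@@H]2/C=C(/C)[C@@H](OC(=O)[C@H](C)CC)C/C=C(/C)C[C@@H](O[Si](C)(C)C(C)(C)C)[C@@H]12.[I-] | intermediate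
24 | (1(10)Z,4Z)-8β-{[tert-butyl(dimethyl)silyl]oxy}-3β-[(2R)-2-methylbutanoyloxy]germacra-1(10),4,11(13)-trien-12,6α-olide (3S,6R,7S,8R) | C=C1C(=O)O[C@@H]2/C=C(/C)[C@@H](OC(=O)[C@H](C)CC)C/C=C(/C)C[C@@H](O[Si](C)(C)C(C)(C)C)[C@@H]12 | intermediate
25 | (1(10)Z,4Z)-8β-hydroxy-3β-[(2R)-2-methylbutanoyloxy]germacra-1(10),4,11(13)-trien-12,6α-olide (3S,6R,7R,8R) | C=C1C(=O)O[C@@H]2/C=C(/C)[C@@H](OC(=O)[C@H](C)CC)C/C=C(/C)C[C@@H](O)[C@@H]12 | intermediate
26 | (4Z)-1β,10β-epoxy-8β-hydroxy-3β-[(2R)-2-methylbutanoyloxy]germacra-4,11(13)-dien-12,6α-olide (1R,3S,6R,7R,8R,10S) | C=C1C(=O)O[C@@H]2/C=C(/C)[C@@H](OC(=O)[C@H](C)CC)C[C@H]3O[C@@]3(C)C[C@@H](O)[C@@H]12 | intermediate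
27 | angelic acid, (2Z)-2-methylbut-2-enoic acid | C/C=C(/C)C(=O)O | starting material
28 | (2Z)-2-methylbut-2-enoic 2,4,6-trichlorobenzoic anhydride | C/C=C(/C)C(=O)OC(=O)c1c(Cl)cc(Cl)cc1Cl | intermediate
29 | (4Z)-8β-angeloyloxy-1β,10β-epoxy-3β-[(2R)-2-methylbutanoyloxy]germacra-4,11(13)-dien-12,6α-olide (1R,3S,6R,7R,8R,10S) | C=C1C(=O)O[C@@H]2/C=C(/C)[C@@H](OC(=O)[C@H](C)CC)C[C@H]3O[C@@]3(C)C[C@@H](OC(=O)/C(C)=C\C)[C@@H]12 | target

**Step count and risks**
Total step count: 18. Longest linear sequence: 18 steps (1 to 29).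

Steps most likely to fail:

Step 2. The auxiliary may transfer its chirality incompletely, or the kinetic cis/trans ratio may leak into the enantiomeric ratio when C6 is equilibrated, so that the cyclobutanone is formed in low enantiomeric purity. The fallback moves the source of absolute configuration to a later catalyst-controlled step. It sets out from acid chloride 3, which is condensed with pyrrolidine (Et3N) to the achiral amide 3-[(4-methoxybenzyl)oxy]-1-(pyrrolidin-1-yl)propan-1-one F1. Under the conditions of step 2 this gives the achiral keteniminium triflate F2, the racemic trans-cyclobutaniminium triflate F3 and, after hydrolysis and equilibration, racemic trans-cyclobutanone, that is 8 together with its enantiomer F4. The racemate is taken through steps 3 and 4, which form the enantiomeric lactone F5 and the enantiomeric aldehyde F6 beside 9 and 10. The methallylboration of step 5 then turns the two enantiomers into diastereomers, 11 and the (4S,5R,1'R)-isomer F7, which are separated by chromatography; the route is rejoined at 11.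

Step 14. Intermolecular metathesis (oligomerisation) may outrun closure of the strained ten-membered ring onto the rigid trans-fused lactone, or the 1,1-disubstituted olefin may not be engaged. The fallback closes the carbocycle before the lactone is in place. It sets out from alcohol 18: LiBH4 (THF, 0 °C) reduces the lactone to the seco-triol F8, whose freely rotating C6–C7 bond removes the ring-fusion constraint. Ring-closing metathesis (second-generation Grubbs catalyst, toluene, high dilution) should give the cyclodecadiene triol F9. TEMPO/PhI(OAc)2 then oxidises the primary alcohol and the derived lactol and so re-forms the γ-lactone as the hydroxy lactone F10. Esterification of its C3 hydroxyl with 19 as in step 13 returns to 21.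

Step 17. Oxygen delivery from the C8 vanadate may be poorly face-selective in the flexible ring, or the C4=C5 olefin may compete. The fallback replaces substrate direction by reagent control. It sets out from silyl ether 24: a Shi epoxidation (fructose-derived chiral ketone of the enantiomeric series that matches the β face, KHSO5, K2CO3, MeCN/dimethoxymethane, 0 °C), which prefers electron-rich trisubstituted olefins, should give the epoxy silyl ether F11. HF·pyridine then removes the silyl group and the route is rejoined at 26.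

**Further compounds**
F1 | step 2 | 3-[(4-methoxybenzyl)oxy]-1-(pyrrolidin-1-yl)propan-1-one | COc1ccc(COCCC(=O)N2CCCC2)cc1
F2 | step 2 | 1-{3-[(4-methoxybenzyl)oxy]prop-1-en-1-ylidene}pyrrolidin-1-ium trifluoromethanesulfonate | COc1ccc(COCC=C=[N+]2CCCC2)cc1.[O-]S(=O)(=O)C(F)(F)F
F3 | step 2 | racemic trans-1-(2-{[(4-methoxybenzyl)oxy]methyl}-3-vinylcyclobutylidene)pyrrolidin-1-ium trifluoromethanesulfonate (one enantiomer drawn) | COc1ccc(COC[C@H]2[C@H](C=C)CC2=[N+]3CCCC3)cc1.[O-]S(=O)(=O)C(F)(F)F
F4 | step 2 | (2R,3S)-2-{[(4-methoxybenzyl)oxy]methyl}-3-vinylcyclobutan-1-one (enantiomer of 8) | O=C1C[C@@H](C=C)[C@@H]1COCc1ccc(OC)cc1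
F5 | step 2 | (4S,5R)-5-{[(4-methoxybenzyl)oxy]methyl}-4-vinyloxolan-2-one (enantiomer of 9) | O=C1C[C@@H](C=C)[C@H](COCc2ccc(OC)cc2)O1
F6 | step 2 | (2R,3R)-2-{[(4-methoxybenzyl)oxy]methyl}-5-oxooxolane-3-carbaldehyde (enantiomer of 10) | O=C1C[C@@H](C=O)[C@H](COCc2ccc(OC)cc2)O1
F7 | step 2 | (4S,5R)-4-[(1R)-1-hydroxy-3-methylbut-3-en-1-yl]-5-{[(4-methoxybenzyl)oxy]methyl}oxolan-2-one | O=C1C[C@@H]([C@H](O)CC(C)=C)[C@H](COCc2ccc(OC)cc2)O1
F8 | step 14 | seco-triol from reduction of the lactone of 18 (C12 primary, C6 and C3 secondary hydroxyls; 3S,6R,7S,8R; 4Z) | OCC[C@H]([C@H](O[Si](C)(C)C(C)(C)C)CC(C)=C)[C@H](O)/C=C(/C)[C@@H](O)CC=C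
F9 | step 14 | (1(10)Z,4Z)-cyclodecadiene triol: C7 bears CH2CH2OH, hydroxyls on C6 and C3, silyl ether on C8 | OCC[C@H]1[C@H](O)/C=C(/C)[C@@H](O)C/C=C(/C)C[C@H]1O[Si](C)(C)C(C)(C)C
F10 | step 14 | (1(10)Z,4Z)-8β-{[tert-butyl(dimethyl)silyl]oxy}-3β-hydroxy-13-norgermacra-1(10),4-dien-12,6α-olide | C1C(=O)O[C@@H]2/C=C(/C)[C@@H](O)C/C=C(/C)C[C@@H](O[Si](C)(C)C(C)(C)C)[C@@H]12
F11 | step 17 | (4Z)-8β-{[tert-butyl(dimethyl)silyl]oxy}-1β,10β-epoxy-3β-[(2R)-2-methylbutanoyloxy]germacra-4,11(13)-dien-12,6α-olide | C=C1C(=O)O[C@@H]2/C=C(/C)[C@@H](OC(=O)[C@H](C)CC)C[C@H]3O[C@@]3(C)C[C@@H](O[Si](C)(C)C(C)(C)C)[C@@H]12
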